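**Plan**
- Retrosynthesis cuts the ester bond between the arachidonoyl carbonyl and O–C1 of the diterpenol first, then the single ring bond C10–C15. The alcohol is numbered from the ester CH2 (C1) along the chain to the ring CH (C10) and round the ring (C11–C15).
- Enabling feature: the alcohol half is geranylgeraniol with its last isoprene unit closed. Ring C10–C15, the C(CH3)2 carbon C15, the C11=C12 ring alkene and the only stereocentre C10 all follow from forming C10–C15.
- Forward: the six-membered ring is closed first, on unprotected all-E geranylgeraniol, by a class 2 terpene cyclase (proton to C14, C10 to C15, proton lost from C12). The C20 acyl chain is joined last by esterification.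
- Stereochemistry: C10 (S) comes from the chair fold enforced by the cyclase pocket. The 2E,6E alkenes are carried over from geranylgeraniol and the four Z alkenes from arachidonic acid.

Key step: step 1

Assumption: all-E geranylgeraniol and arachidonic acid are purchased; the cyclase variant is treated as a catalyst, so its directed evolution and expression are not counted as steps.

**Step 1**
Reactants: 1 (2E,6E,10E)-geranylgeraniol
Product: 3 (2E,6E)-3,7-dimethyl-9-[(1S)-2,6,6-trimethylcyclohex-2-en-1-yl]nona-2,6-dien-1-ol, via enzyme-bound C11 carbocation 2 (not isolated)
Conditions: evolved variant of Alicyclobacillus acidocaldarius squalene–hopene cyclase (E. coli lysate), citrate buffer pH 6.0, 0.2% Triton X-100, 50 °C, dark, argon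
Reagents that add atoms: none
Why: Proposed new method: the aspartic acid of the cyclase's DXDD motif protonates C14 of the C14=C15 alkene of chair-folded 1, C10 of the C10=C11 alkene bonds to C15 in the same event to give enzyme-bound tertiary C11 cation 2, and an active-site base takes a proton from C12 to leave the C11=C12 ring alkene of 3. The closest known reaction types are squalene–hopene cyclase variants that arrest after ring A on squalene and on geranylacetone but deprotonate the C11 methyl group, and an oxidosqualene cyclase that releases camelliol C, a monocyclic triterpenol with the alkene inside the ring; polyprenols with a free CH2OH terminus are accepted by this enzyme class. The one ring closes in the 6-endo-trig mode, both carbons of the attacking C10=C11 alkene becoming ring members. C10 is the only new stereocentre and is set by the enzyme: the pro-chair fold that these cyclases impose on the E-configured terminus puts the C9 chain equatorial and delivers C15 to one face of C10, the sense that gives C5 of hopene and here the S configuration. The step needs initiation at the terminus only, arrest after one ring and proton loss from C12 rather than from the methyl group; the substrate contributes the most basic (isopropylidene) alkene, the E geometry and Markovnikov polarity that make C10 the nucleophile and C11 the cationic centre, and a C2=C3 alkene deactivated by the allylic oxygen, whereas exclusion of the C6=C7 alkene and placement of the base must be evolved into the pocket (bulkier first-shell residues at the ring A/ring B boundary, such as at Y420, G600 or L607, with GC–MS screening).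

**Step 2**
Reactants: 3 (2E,6E)-3,7-dimethyl-9-[(1S)-2,6,6-trimethylcyclohex-2-en-1-yl]nona-2,6-dien-1-ol, 4 arachidonic acid
Product: 6 (2E,6E)-3,7-dimethyl-9-[(1S)-2,6,6-trimethylcyclohex-2-en-1-yl]nona-2,6-dien-1-yl (5Z,8Z,11Z,14Z)-icosa-5,8,11,14-tetraenoate, via arachidonoyl O-acylisourea 5 (not isolated)
Conditions: DIC (1.2 equiv), DMAP (0.1 equiv), BHT (trace), CH2Cl2, 0 °C to rt, argon, dark
Reagents that add atoms: none
Why: Steglich esterification: DIC turns acid 4 into O-acylisourea 5, from which DMAP relays the acyl group to the unhindered primary allylic hydroxyl of 3 under neutral conditions at or below room temperature, so that the skipped Z-tetraene, the trisubstituted alkenes and the C10 stereocentre are left untouched and no new stereocentre arises.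

**Compound list**
1 | (2E,6E,10E)-geranylgeraniol, (2E,6E,10E)-3,7,11,15-tetramethylhexadeca-2,6,10,14-tetraen-1-ol | OC/C=C(\C)CC/C=C(\C)CC/C=C(\C)CCC=C(C)C | starting material
2 | enzyme-bound C11 carbocation, 2-[(3E,7E)-9-hydroxy-3,7-dimethylnona-3,7-dien-1-yl]-1,3,3-trimethylcyclohexylium with the ring CH configured as in 3 | OC/C=C(\C)CC/C=C(\C)CC[C@@H]1[C+](C)CCCC1(C)C | intermediate
3 | (2E,6E)-3,7-dimethyl-9-[(1S)-2,6,6-trimethylcyclohex-2-en-1-yl]nona-2,6-dien-1-ol | OC/C=C(\C)CC/C=C(\C)CC[C@@H]1C(C)=CCCC1(C)C | intermediate
4 | arachidonic acid, (5Z,8Z,11Z,14Z)-icosa-5,8,11,14-tetraenoic acid | CCCCC/C=C\C/C=C\C/C=C\C/C=C\CCCC(=O)O | starting material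
5 | arachidonoyl O-acylisourea, N,N'-diisopropyl-O-[(5Z,8Z,11Z,14Z)-icosa-5,8,11,14-tetraenoyl]isourea | CCCCC/C=C\C/C=C\C/C=C\C/C=C\CCCC(=O)OC(=NC(C)C)NC(C)C | intermediate
6 | (2E,6E)-3,7-dimethyl-9-[(1S)-2,6,6-trimethylcyclohex-2-en-1-yl]nona-2,6-dien-1-yl (5Z,8Z,11Z,14Z)-icosa-5,8,11,14-tetraenoate | CCCCC/C=C\C/C=C\C/C=C\C/C=C\CCCC(=O)OC/C=C(\C)CC/C=C(\C)CC[C@@H]1C(C)=CCCC1(C)C | target

**Totals and risks**
Total step count: 2. Longest linear sequence: 2 steps (1 to 3 to 6). The route has only two steps, so both are assessed, the riskier first.

1. Step 1 (proposed new method). The cation formed on ring closure may be quenched by proton loss from the C11 methyl group instead of from C12. It may also be captured by the C6=C7 alkene, so that a second ring forms, or turnover on the C20 alcohol may stay too low for preparative work. The fallback sets out from 1 and comes back to the route at 3, and both of its operations are of demonstrated type. Ring closure is left to a cyclase variant of the kind already shown on squalene and geranylacetone, which arrests after ring A and deprotonates the methyl group. This should give the exocyclic isomer (2E,6E)-9-[(1S)-2,2-dimethyl-6-methylidenecyclohexyl]-3,7-dimethylnona-2,6-dien-1-ol F1, with the same C10–C15 bond and the same C10 configuration. The alkene is then moved into the ring in a separate chemical step by cobalt-hydride hydrogen-atom-transfer isomerisation. The conditions would be Co(salen)Cl, namely chlorido[N,N'-bis(3,5-di-tert-butylsalicylidene)-1,2-cyclohexanediaminato]cobalt, with catalytic PhSiH3 in benzene at rt. This method addresses 1,1-disubstituted alkenes in preference to the trisubstituted C2=C3 and C6=C7 alkenes. The hydrogen should be returned from the accessible C12 methylene rather than from the congested C10–H, giving 3 with the stereocentre untouched.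

2. Step 2. Acyl transfer to the alcohol may be slower than the O-to-N acyl shift in 5, which would divert the acid into an unreactive N-acylurea. The skipped tetraene may also autoxidise during a prolonged reaction. The fallback sets out from 3 and 4 and comes back at 6, and it reverses the polarity of the coupling so that the acid is never activated. Alcohol 3 would be converted with PBr3 (Et2O, −10 °C) into (2E,6E)-1-bromo-3,7-dimethyl-9-[(1S)-2,6,6-trimethylcyclohex-2-en-1-yl]nona-2,6-diene F2. Acid 4 would be converted with Cs2CO3 (1 equiv, DMF) into caesium (5Z,8Z,11Z,14Z)-icosa-5,8,11,14-tetraenoate F3. SN2 O-alkylation of the carboxylate by the primary allylic bromide at rt under argon should then give 6 with the 2E geometry retained.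

**Further compounds**
F1 | step 1 | (2E,6E)-9-[(1S)-2,2-dimethyl-6-methylidenecyclohexyl]-3,7-dimethylnona-2,6-dien-1-ol | OC/C=C(\C)CC/C=C(\C)CC[C@@H]1C(=C)CCCC1(C)C
F2 | step 2 | (2E,6E)-1-bromo-3,7-dimethyl-9-[(1S)-2,6,6-trimethylcyclohex-2-en-1-yl]nona-2,6-diene | BrC/C=C(\C)CC/C=C(\C)CC[C@@H]1C(C)=CCCC1(C)C
F3 | step 2 | caesium (5Z,8Z,11Z,14Z)-icosa-5,8,11,14-tetraenoate | CCCCC/C=C\C/C=C\C/C=C\C/C=C\CCCC(=O)[O-].[Cs+]
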